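**Retrosynthetic overview**
- Endgame: the target comes from its C6 diethyl acetal; the C15 carbinol is set last by exo-face hydride reduction of the 16-en-15-one.
- Ring D (C13–C16) comes from a 5-exo vinyl-radical closure of a C8 2-bromoallylic alcohol onto the C12=C13 olefin of ring C.
- Key disconnection: C9–C10 (spiro centre; C6 and C7 carbonyls are 1,6-related), made together with C4–C5 and C8–C15 in one reductive titanium cascade from an acyclic epoxy-olefin ester; the C10 radical adds to the enoate β-carbon and the enolate is trapped by 2-bromoacrolein.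
- The acyclic ester comes from cyclohexa-1,4-diene-1-carboxylic acid (ring C, Diels–Alder) and an epoxy diol; the diol comes from vinylalumination of ethyl 4,4-diethoxybut-2-ynoate with 4-methylpent-3-enal (C1 by CBS reduction, C3 by Shi epoxidation).
- Ring order: C (Diels–Alder) → A → δ-lactone (same flask) → D.

Assumption: ent-kaurane numbering (C1–C20) is used for all atoms, also in acyclic precursors, and where C15 or C8 is an epimer mixture that centre is left undefined in the SMILES.

**Step 1**
Reactants: 1 4-methylpent-3-en-1-ol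
Product: 2 4-methylpent-3-enal
Conditions: Dess–Martin periodinane, CH2Cl2, 0 °C to rt; filtered solution used at once
Reagents that add atoms: none
Why: Dess–Martin oxidation of the primary alcohol stops at the aldehyde under near-neutral conditions, so the β,γ-double bond does not move into conjugation.

**Step 2**
Reactants: 3 3,3-diethoxyprop-1-yne
Product: 5 ethyl 4,4-diethoxybut-2-ynoate, via lithium acetylide 4 (not isolated)
Conditions: n-BuLi, THF, −78 °C; then ClCO2Et, −78 to 0 °C
Reagents that add atoms: ethyl chloroformate, CCOC(=O)Cl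
Why: Deprotonation of the terminal alkyne and C-acylation of the acetylide by the chloroformate gives the ynoate (acetylide alkoxycarbonylation).

**Step 3**
Reactants: 5 ethyl 4,4-diethoxybut-2-ynoate; 2 4-methylpent-3-enal
Product: 7 ethyl (2Z)-4,4-diethoxy-2-(1-hydroxy-4-methylpent-3-en-1-yl)but-2-enoate (racemic), via vinylalane 6 (not isolated)
Conditions: i-Bu2AlH, N-methylmorpholine N-oxide, THF, 0 °C; then 2, 0 °C to rt; aqueous work-up
Reagents that add atoms: none
Why: Conjugate syn-hydroalumination gives the α-alumino acrylate (aluminium allenolate), which adds to the aldehyde on the side of the vinylic H (vinylalumination, a reductive Morita–Baylis–Hillman-type aldol), so the acetal carbon C6 ends cis to the ester carbon C20; C1 is formed racemic.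

**Step 4**
Reactants: 7 racemic allylic alcohol
Product: 8 ethyl (2Z)-4,4-diethoxy-2-(4-methylpent-3-enoyl)but-2-enoate
Conditions: Dess–Martin periodinane, CH2Cl2, 0 °C, 30 min; filtered cold and used at once
Reagents that add atoms: none
Why: Dess–Martin oxidation of the secondary alcohol works without base, which would scramble the alkylidene geometry or conjugate the skipped enone.

**Step 5**
Reactants: 8 alkylidene β-keto ester
Product: 9 ethyl (2Z)-4,4-diethoxy-2-[(1S)-1-hydroxy-4-methylpent-3-en-1-yl]but-2-enoate
Conditions: (R)-2-methyl-CBS-oxazaborolidine (20 mol %), catecholborane, toluene, −78 °C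
Reagents that add atoms: none
Why: Corey–Bakshi–Shibata 1,2-reduction in which the alkenyl group acts as the large substituent, so the (R)-catalyst delivers hydride to give the (S)-carbinol at C1.

**Step 6**
Reactants: 9 (S)-hydroxy ester
Product: 10 (2E)-4,4-diethoxy-2-[(1S)-1-hydroxy-4-methylpent-3-en-1-yl]but-2-en-1-ol
Conditions: i-Bu2AlH (3.5 equiv), CH2Cl2, −78 °C
Reagents that add atoms: none
Why: 1,2-Reduction of the conjugated ethyl ester gives the primary allylic alcohol (C20) and leaves the acetal, both olefins and the olefin geometry untouched.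

**Step 7**
Reactants: 10 diol
Product: 11 (2E)-2-{(1S)-2-[(2R)-3,3-dimethyloxiran-2-yl]-1-hydroxyethyl}-4,4-diethoxybut-2-en-1-ol
Conditions: Shi ketone (D-fructose-derived, 30 mol %), KHSO5, K2CO3, Bu4NHSO4, MeCN–CH2(OMe)2–aqueous buffer pH 10.5, 0 °C; chromatography on Et3N-deactivated silica
Reagents that add atoms: potassium peroxymonosulfate, [K+].[O-]S(=O)(=O)OO
Why: Shi asymmetric epoxidation: the chiral dioxirane attacks only the electron-rich isopropylidene olefin (the allylically tri-oxygenated C5=C10 olefin is deactivated) through the spiro transition state and gives the (R)-epoxide (C3) under reagent control.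

**Step 8**
Reactants: 12 buta-1,3-diene; 13 prop-2-ynoic acid
Product: 14 cyclohexa-1,4-diene-1-carboxylic acid
Conditions: toluene, hydroquinone (cat.), sealed tube, 100 °C
Reagents that add atoms: none
Why: Diels–Alder cycloaddition of the alkynoic acid gives ring C as an achiral 1,4-diene that holds both the conjugated acceptor olefin (C8=C9) and the isolated olefin (C12=C13) used later.

**Step 9**
Reactants: 11 epoxy diol; 14 cyclohexa-1,4-diene-1-carboxylic acid
Product: 15 C20 cyclohexa-1,4-diene-1-carboxylate of 11 (C1 hydroxyl free)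
Conditions: DCC, DMAP (cat.), CH2Cl2, −20 to 0 °C
Reagents that add atoms: none
Why: Steglich esterification acylates the primary allylic alcohol (C20) much faster than the hindered secondary one (C1), under neutral conditions that spare the epoxide.

**Step 10**
Reactants: 15 hydroxy ester
Product: 16 [(2E)-2-{(1S)-1-acetoxy-2-[(2R)-3,3-dimethyloxiran-2-yl]ethyl}-4,4-diethoxybut-2-en-1-yl] cyclohexa-1,4-diene-1-carboxylate
Conditions: Ac2O, Et3N, DMAP (cat.), CH2Cl2, 0 °C
Reagents that add atoms: acetic anhydride, CC(=O)OC(C)=O
Why: DMAP-catalysed acetylation puts the C1 acetate of the target on the only free hydroxyl, before any other hydroxyl exists, so no later differentiation is needed.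

**Step 11**
Reactants: 17 prop-2-enal
Product: 19 2-bromoprop-2-enal, via 2,3-dibromopropanal 18 (not isolated)
Conditions: Br2, CH2Cl2, −78 °C; then Et3N, −78 to 0 °C; used fresh
Reagents that add atoms: bromine, BrBr
Why: Bromine addition to the olefin followed by E1cB loss of HBr from the α-bromo aldehyde gives the α-bromo enal (bromination–dehydrobromination).

**Step 12**
Reactants: 16 epoxy-olefin ester; 19 2-bromoprop-2-enal
Product: 21 C8-(2-bromo-1-hydroxyallyl) spirolactone (C15 epimers), via titanium enolate 20 (not isolated)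
Conditions: (C5H5)2TiCl2 (3 equiv), Zn dust, THF, rt [gives (C5H5)2TiCl]; added over 4 h to 16 (0.005 M in THF), rt; then 19 (5 equiv), −78 to −20 °C; aq. NaHCO3
Reagents that add atoms: none
Why: Proposed new method: trivalent titanium opens the epoxide homolytically at the tertiary carbon (the C3–O bond and its configuration are kept), the C4 radical closes ring A 6-endo onto C5 through a chair with the C3–OTi, C1–OAc and C6 acetal groups equatorial, and the resulting tertiary C10 radical – a nucleophilic, reversed-polarity form of the carbon that lies β to the masked C6 aldehyde and would be the cationic terminus of an ordinary epoxy-olefin cyclization – adds 6-endo to C9, the electrophilic β-carbon of the tethered enoate (two carbons that are normally both acceptors, C6/C7 being 1,6-related), bonding on the equatorial face of C10 away from the axial C4 methyl and with the C8/C14 flank of ring C turned to the less hindered C1 side, after which a second trivalent titanium reduces the α-ester radical to titanium enolate 20, which adds to 19 on the face syn to H9 (anti to the C10/C11 flank) to make the C8 quaternary centre; the closest known chemistry is titanocene-mediated epoxypolyene radical cyclization, Nugent–RajanBabu epoxide/acrylate conjugate addition with lactone formation, and Reformatsky-type aldol additions of titanocene enolates.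

**Step 13**
Reactants: 21 vinyl bromide
Product: 22 1-acetoxy-6,6-diethoxy-3,15-dihydroxy-6,7-seco-ent-kaur-16-en-7,20-olide (C15 epimers)
Conditions: Bu3SnH (0.05 M), AIBN (cat.), benzene, 80 °C
Reagents that add atoms: none
Why: Stork vinyl-radical cyclization: the C16 vinyl radical closes 5-exo onto C13 of the ring C olefin (a high stannane concentration traps the kinetic bicyclo[3.2.1]octane before rearrangement to the [2.2.2] isomer), the one-carbon tether forces the cis bridge and so the C13 configuration, and the C12 radical is reduced by the stannane.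

**Step 14**
Reactants: 22 allylic alcohol (C15 epimers)
Product: 23 1-acetoxy-6,6-diethoxy-3-hydroxy-15-oxo-6,7-seco-ent-kaur-16-en-7,20-olide
Conditions: MnO2, CH2Cl2, rt
Reagents that add atoms: none
Why: MnO2 oxidizes only the allylic C15 alcohol (both epimers converge) to the 16-en-15-one and leaves the saturated C3 alcohol alone, which erases the unselective aldol stereocentre.

**Step 15**
Reactants: 23 enone
Product: 24 1-acetoxy-6,6-diethoxy-3,15-dihydroxy-6,7-seco-ent-kaur-16-en-7,20-olide with the 15-OH of the target
Conditions: NaBH4, CeCl3·7H2O, MeOH, −78 °C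
Reagents that add atoms: none
Why: Luche 1,2-reduction: hydride attacks the cyclopentenone from the open exo face of the bicyclo[3.2.1]octane (away from the C9–C11–C12 bridge), which puts the 15-OH on the face turned toward that bridge as in the target, without touching lactone, acetate or acetal.

**Step 16**
Reactants: 24 diethyl acetal
Product: 25 target CNP0536233.1
Conditions: pyridinium p-toluenesulfonate, acetone–H2O (10:1), 40 °C
Reagents that add atoms: water, O
Why: Mild acid-catalysed acetal hydrolysis releases the C6 aldehyde, which stays equatorial (the thermodynamic configuration) at C5, and the allylic alcohol, acetate and lactone survive.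

**Compound list**
1 | 4-methylpent-3-en-1-ol | CC(C)=CCCO | starting material
2 | 4-methylpent-3-enal | CC(C)=CCC=O | intermediate
3 | 3,3-diethoxyprop-1-yne | CCOC(OCC)C#C | starting material
4 | (3,3-diethoxyprop-1-yn-1-yl)lithium (not isolated) | CCOC(OCC)C#C[Li] | intermediate
5 | ethyl 4,4-diethoxybut-2-ynoate | CCOC(=O)C#CC(OCC)OCC | intermediate
6 | ethyl (2E)-2-[bis(2-methylpropyl)alumanyl]-4,4-diethoxybut-2-enoate (Al cis to the vinylic H, ester cis to the acetal carbon; not isolated) | CCOC(=O)/C(=C\C(OCC)OCC)[Al](CC(C)C)CC(C)C | intermediate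
7 | ethyl (2Z)-4,4-diethoxy-2-(1-hydroxy-4-methylpent-3-en-1-yl)but-2-enoate, racemic at C1 | CCOC(=O)/C(=C\C(OCC)OCC)C(O)CC=C(C)C | intermediate
8 | ethyl (2Z)-4,4-diethoxy-2-(4-methylpent-3-enoyl)but-2-enoate | CCOC(=O)/C(=C\C(OCC)OCC)C(=O)CC=C(C)C | intermediate
9 | ethyl (2Z)-4,4-diethoxy-2-[(1S)-1-hydroxy-4-methylpent-3-en-1-yl]but-2-enoate | CCOC(=O)/C(=C\C(OCC)OCC)[C@@H](O)CC=C(C)C | intermediate
10 | (2E)-4,4-diethoxy-2-[(1S)-1-hydroxy-4-methylpent-3-en-1-yl]but-2-en-1-ol (CH2OH cis to the acetal carbon) | CCOC(OCC)/C=C(\CO)[C@@H](O)CC=C(C)C | intermediate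
11 | (2E)-2-{(1S)-2-[(2R)-3,3-dimethyloxiran-2-yl]-1-hydroxyethyl}-4,4-diethoxybut-2-en-1-ol | CCOC(OCC)/C=C(\CO)[C@@H](O)C[C@H]1OC1(C)C | intermediate
12 | buta-1,3-diene | C=CC=C | starting material
13 | prop-2-ynoic acid | C#CC(=O)O | starting material
14 | cyclohexa-1,4-diene-1-carboxylic acid | OC(=O)C1=CCC=CC1 | intermediate
15 | [(2E)-2-{(1S)-2-[(2R)-3,3-dimethyloxiran-2-yl]-1-hydroxyethyl}-4,4-diethoxybut-2-en-1-yl] cyclohexa-1,4-diene-1-carboxylate | CCOC(OCC)/C=C(\COC(=O)C1=CCC=CC1)[C@@H](O)C[C@H]1OC1(C)C | intermediate
16 | [(2E)-2-{(1S)-1-acetoxy-2-[(2R)-3,3-dimethyloxiran-2-yl]ethyl}-4,4-diethoxybut-2-en-1-yl] cyclohexa-1,4-diene-1-carboxylate | CCOC(OCC)/C=C(\COC(=O)C1=CCC=CC1)[C@@H](OC(C)=O)C[C@H]1OC1(C)C | intermediate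
17 | prop-2-enal (acrolein) | C=CC=O | starting material
18 | 2,3-dibromopropanal (not isolated) | O=CC(Br)CBr | intermediate
19 | 2-bromoprop-2-enal | C=C(Br)C=O | intermediate
20 | bis-titanium species after the radical cascade: ring A (1-OAc, 3-O–Ti(C5H5)2Cl, 4,4-dimethyl, 5-CH(OEt)2, all equatorial) spiro at C10 to the six-membered ketene acetal ring whose C7 oxygen carries Ti(C5H5)2Cl, fused at C8–C9 to the cyclohex-12-ene ring C (tetravalent titanium; not isolated) | Cl[Ti](C1C=CC=C1)(C1C=CC=C1)OC1=C2CC=CC[C@H]2[C@]2(CO1)[C@@H](OC(C)=O)C[C@@H](O[Ti](Cl)(C1C=CC=C1)C1C=CC=C1)C(C)(C)[C@H]2C(OCC)OCC | intermediate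
21 | tricyclic aldol adduct: ring A as in the target but with 5-CH(OEt)2, spiro at C10 to the δ-lactone (C10–C20–O–C7(=O)–C8–C9), which is cis-fused to cyclohex-12-ene ring C; C8 carries CH(OH)C(Br)=CH2 cis to H9; C1, C3, C5, C8, C9, C10 as in the target, C15 epimer mixture | C=C(Br)C(O)[C@]12CC=CC[C@H]1[C@]1(COC2=O)[C@@H](OC(C)=O)C[C@@H](O)C(C)(C)[C@H]1C(OCC)OCC | intermediate
22 | 1-acetoxy-6,6-diethoxy-3,15-dihydroxy-6,7-seco-ent-kaur-16-en-7,20-olide, all centres as in the target except C15 (epimer mixture) | C=C1[C@@H]2CC[C@@H]3[C@](C2)(C(=O)OC[C@]32[C@@H](OC(C)=O)C[C@@H](O)C(C)(C)[C@H]2C(OCC)OCC)C1O | intermediate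
23 | 1-acetoxy-6,6-diethoxy-3-hydroxy-15-oxo-6,7-seco-ent-kaur-16-en-7,20-olide | C=C1[C@@H]2CC[C@@H]3[C@](C2)(C(=O)OC[C@]32[C@@H](OC(C)=O)C[C@@H](O)C(C)(C)[C@H]2C(OCC)OCC)C1=O | intermediate
24 | 1-acetoxy-6,6-diethoxy-3,15-dihydroxy-6,7-seco-ent-kaur-16-en-7,20-olide, 15-OH on the ring D face turned toward C9–C11–C12 | C=C1[C@@H]2CC[C@@H]3[C@](C2)(C(=O)OC[C@]32[C@@H](OC(C)=O)C[C@@H](O)C(C)(C)[C@H]2C(OCC)OCC)[C@@H]1O | intermediate
25 | CNP0536233.1: 1-acetoxy-3,15-dihydroxy-6-oxo-6,7-seco-ent-kaur-16-en-7,20-olide (C1 S, C3 R; 1-OAc, 3-OH and 5-CHO equatorial on ring A) | C=C1[C@@H]2CC[C@@H]3[C@](C2)(C(=O)OC[C@]32[C@@H](OC(C)=O)C[C@@H](O)C(C)(C)[C@H]2C=O)[C@@H]1O | target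

**Totals**
Total steps: 16. Longest linear sequence: 13 steps (1 → 2 → 7 → 8 → 9 → 10 → 11 → 15 → 16 → 21 → 22 → 23 → 24 → 25).

**Steps most likely to fail**

Step 12 (titanium cascade with aldol termination).
- Risks: the ester tether must adopt the s-cis form for the 6-endo addition; the C10 radical has β-acyloxy groups and may be trapped by titanium and eliminated; the bis-allylic C–H bonds of the diene can quench radicals; the hindered titanium enolate must add to the aldehyde while trivalent titanium is still present.
- Fallback (sets out from 16, comes back at 21): run the titanium bicyclization without the aldehyde and quench enolate 20 at −78 °C with N-bromosuccinimide to give the tertiary α-bromo lactone F1 (C8 epimers, both usable). A Reformatsky reaction of F1 with 19 (activated Zn, THF, 0 °C) then forms the C8–C15 bond through the zinc enolate, away from the titanium reagents, and gives 21.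

Step 13 (vinyl-radical ring D closure).
- Risks: 6-endo closure or homoallyl rearrangement to the bicyclo[2.2.2]octane, and 1,5-hydrogen shift in the vinyl radical.
- Fallback (sets out from 16, comes back at 22): carry out step 12 with 3-(trimethylsilyl)prop-2-ynal in place of 19 to obtain the silyl propargylic alcohol F2. Remove the silyl group with Bu4NF/AcOH (THF, 0 °C) to give the terminal propargylic alcohol F3. Close ring D by a palladium-hydride reductive enyne cyclization (Pd2(dba)3·CHCl3, P(o-tol)3, AcOH, Et3SiH, toluene, rt): hydropalladation of the alkyne, 5-exo carbopalladation of C12=C13 and silane reduction of the C12–Pd bond give 22 with the exocyclic methylene and no tin.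

Step 5 (asymmetric reduction of the geometry-labile alkylidene β-keto ester).
- Risks: E/Z scrambling or conjugation of 8, and modest enantioselectivity.
- Fallback (sets out from 7, comes back at 9): skip ketone 8 and resolve racemic 7 by lipase-catalysed acylation (Amano lipase PS, vinyl acetate, t-BuOMe, 30 °C). The (R)-alcohol is acetylated to the (R)-acetate F4 and the unreacted (S)-alcohol is 9, at the cost of half the material.

**Further compounds**
F1 | step 12 | 8-bromo analogue of the cascade lactone: ring A/spiro-δ-lactone/cyclohex-12-ene tricycle with Br on C8 (C8 epimers), 3-OH free | BrC12CC=CC[C@H]1[C@]1(COC2=O)[C@@H](OC(C)=O)C[C@@H](O)C(C)(C)[C@H]1C(OCC)OCC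
F2 | step 13 | analogue of 21 with CH(OH)C≡C–SiMe3 on C8 (C15 epimers) | C[Si](C)(C)C#CC(O)[C@]12CC=CC[C@H]1[C@]1(COC2=O)[C@@H](OC(C)=O)C[C@@H](O)C(C)(C)[C@H]1C(OCC)OCC
F3 | step 13 | analogue of 21 with CH(OH)C≡CH on C8 (C15 epimers) | C#CC(O)[C@]12CC=CC[C@H]1[C@]1(COC2=O)[C@@H](OC(C)=O)C[C@@H](O)C(C)(C)[C@H]1C(OCC)OCC
F4 | step 5 | ethyl (2Z)-2-[(1R)-1-acetoxy-4-methylpent-3-en-1-yl]-4,4-diethoxybut-2-enoate | CCOC(=O)/C(=C\C(OCC)OCC)[C@H](OC(C)=O)CC=C(C)C
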